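**Retrosynthetic overview**
1. The strategy rests on ring A carrying O1 (on C8a) and the C4 carbonyl (on C4a) on two adjacent carbons. Both bonds, O1–C8a and C4–C4a, are cut at once. This gives a ring A aryne and a methyl 2-aryl-3-hydroxyacrylate that holds C2, C3, C4 and ring B.
2. The aryne carries an extra chlorine at the future C5 to fix the orientation of addition. The final hydrogenolysis removes it together with the two benzyl ethers.
3. The hydroxyacrylate comes from C-formylation of the ring B arylacetate, which comes from the aryl methyl ketone by oxidative 1,2-aryl shift. The ketone comes from 2,4,6-trihydroxyacetophenone by C-prenylation and methylation of the hydroxyl between acetyl and prenyl. Acid then closes ring D onto the only hydroxyl still next to the prenyl chain.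
4. The aryne precursor comes from 5-chlororesorcinol by bromination, double O-silylation, retro-Brook shift with triflation, and benzylation. Silicon is placed through a bromine because a directed lithiation would have to choose between the site next to Cl and the site next to OBn.
5. Ring order: rings B and A are bought, ring D (dimethyldihydropyran) closes in step 4, and ring C (pyranone) closes in step 12.

Key step: step 12

Remark on the chemistry: the target has no stereocentre. The only stereochemical element of the route is the Z geometry of the hydroxyacrylate, which may equilibrate with its aldehyde tautomer and is set again when the enolate is formed.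

**Step 1**
Reactants: 1 2,4,6-trihydroxyacetophenone; 2 prenyl bromide
Product: 3 2,4,6-trihydroxy-3-(3-methylbut-2-enyl)acetophenone
Conditions: KOH (1.0 equiv), H2O, 0 °C to rt; 2 (1.0 equiv) added slowly
Reagents that add atoms: none
Why: C-alkylation of an ambident phenolate, in which water solvates the oxygens so that the soft allylic bromide is taken up at ring carbon C3 (equivalent to C5), and one equivalent of 2 holds back a second prenylation.

**Step 2**
Reactants: 3 2,4,6-trihydroxy-3-(3-methylbut-2-enyl)acetophenone
Product: 4 2-hydroxy-4,6-bis(methoxymethoxy)-3-(3-methylbut-2-enyl)acetophenone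
Conditions: MOMCl (2.1 equiv), iPr2NEt (2.5 equiv), CH2Cl2, 0 °C to rt
Reagents that add atoms: chloromethyl methyl ether, COCCl
Why: Site-selective phenol O-alkylation (MOM ether formation), in which the unchelated 4-OH and the less crowded 6-OH react while the 2-OH, wedged between acetyl and prenyl and hydrogen-bonded to the carbonyl, should be left.

**Step 3**
Reactants: 4 2-hydroxy-4,6-bis(methoxymethoxy)-3-(3-methylbut-2-enyl)acetophenone
Product: 5 2-methoxy-4,6-bis(methoxymethoxy)-3-(3-methylbut-2-enyl)acetophenone
Conditions: MeI (3 equiv), K2CO3, DMF, 40 °C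
Reagents that add atoms: iodomethane, CI
Why: Williamson ether synthesis on the only free phenol, with a polar solvent and gentle heat to break the chelate, which fixes the methoxy group between the acetyl-bearing and the prenyl-bearing carbon.

**Step 4**
Reactants: 5 2-methoxy-4,6-bis(methoxymethoxy)-3-(3-methylbut-2-enyl)acetophenone
Product: 7 6-acetyl-7-hydroxy-5-methoxy-2,2-dimethylchroman, via prenylated diol 6 (not isolated)
Conditions: p-TsOH·H2O (0.3 equiv), MeOH, 60 °C; then solvent change to toluene, 90 °C
Reagents that add atoms: none
Why: Acid-catalysed acetal exchange frees both phenols, and the same acid then protonates the alkene in the Markovnikov sense so that the tertiary cation is caught by the 4-OH, the only hydroxyl next to the side chain (6-endo hydroalkoxylation closing ring D), which leaves no regiochemical choice.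

**Step 5**
Reactants: 7 6-acetyl-7-hydroxy-5-methoxy-2,2-dimethylchroman
Product: 8 6-acetyl-7-(benzyloxy)-5-methoxy-2,2-dimethylchroman
Conditions: BnBr (1.3 equiv), K2CO3, DMF, 60 °C
Reagents that add atoms: benzyl bromide, BrCc1ccccc1
Why: Williamson ether synthesis on the single, chelated phenol, giving a protecting group that falls in the final hydrogenolysis.

**Step 6**
Reactants: 8 6-acetyl-7-(benzyloxy)-5-methoxy-2,2-dimethylchroman
Product: 9 methyl 2-[7-(benzyloxy)-5-methoxy-2,2-dimethylchroman-6-yl]acetate
Conditions: Tl(NO3)3·3H2O (1.1 equiv), MeOH/HC(OMe)3 1:1, rt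
Reagents that add atoms: methanol, CO
Why: Oxidative 1,2-aryl migration of an aryl methyl ketone, in which the methyl enol ether is oxythallated, the electron-rich ring B shifts to the former methyl carbon as trivalent thallium leaves as monovalent thallium, and methanol captures the cation as the methyl ester.

**Step 7**
Reactants: 9 methyl 2-[7-(benzyloxy)-5-methoxy-2,2-dimethylchroman-6-yl]acetate; 10 methyl formate
Product: 12 methyl (Z)-2-[7-(benzyloxy)-5-methoxy-2,2-dimethylchroman-6-yl]-3-hydroxyacrylate, via sodium enolate 11 (not isolated)
Conditions: NaH (2.5 equiv), 10 (10 equiv), THF, 0 °C to rt; then 1 M HCl, 0 °C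
Reagents that add atoms: none
Why: Crossed Claisen condensation with a non-enolisable formate, driven by the stabilised enolate 11, and on acidification the enol should settle in the Z form held by the O–H···O=C hydrogen bond to the ester.

**Step 8**
Reactants: 13 5-chlororesorcinol
Product: 14 4-bromo-5-chlororesorcinol
Conditions: NBS (1.0 equiv), MeCN, −20 °C to 0 °C
Reagents that add atoms: N-bromosuccinimide, O=C1CCC(=O)N1Br
Why: Electrophilic aromatic bromination at C4 (equivalent to C6), which is para to one hydroxyl and ortho to the other and is the usual site of resorcinol monohalogenation, with low temperature and one equivalent of NBS limiting dibromination.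

**Step 9**
Reactants: 14 4-bromo-5-chlororesorcinol
Product: 15 4-bromo-5-chloro-1,3-bis(trimethylsilyloxy)benzene
Conditions: HN(SiMe3)2 (1.5 equiv), THF, 70 °C; volatiles removed in vacuo
Reagents that add atoms: hexamethyldisilazane, C[Si](C)(C)N[Si](C)(C)C
Why: Base-free O-silylation of both phenols that gives only ammonia beside the product, so 15 can be used after evaporation.

**Step 10**
Reactants: 15 4-bromo-5-chloro-1,3-bis(trimethylsilyloxy)benzene
Product: 18 3-chloro-5-hydroxy-2-(trimethylsilyl)phenyl trifluoromethanesulfonate, via lithium phenoxide 16 (not isolated), via silyl ether triflate 17 (not isolated)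
Conditions: n-BuLi (1.05 equiv), THF, −78 °C; Tf2O (1.1 equiv), −78 °C; then MeOH, citric acid (0.1 equiv), 0 °C to rt
Reagents that add atoms: trifluoromethanesulfonic anhydride, O=S(=O)(OS(=O)(=O)C(F)(F)F)C(F)(F)F
Why: Bromine–lithium exchange followed by retro-Brook rearrangement, in which only the silyl group on the oxygen next to the metalated carbon can make the 1,3 O-to-C shift, so the two resorcinol oxygens are told apart, only phenoxide 16 is triflated, and the remaining aryl silyl ether of 17 falls off in mildly acidic methanol.

**Step 11**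
Reactants: 18 3-chloro-5-hydroxy-2-(trimethylsilyl)phenyl trifluoromethanesulfonate
Product: 19 5-(benzyloxy)-3-chloro-2-(trimethylsilyl)phenyl trifluoromethanesulfonate
Conditions: BnOH (1.2 equiv), PPh3 (1.3 equiv), DIAD (1.3 equiv), THF, 0 °C to rt
Reagents that add atoms: benzyl alcohol, OCc1ccccc1
Why: Mitsunobu etherification of an acidic phenol under neutral conditions, chosen so that no base or fluoride can trigger the silyl triflate early.

**Step 12**
Reactants: 12 methyl (Z)-2-[7-(benzyloxy)-5-methoxy-2,2-dimethylchroman-6-yl]-3-hydroxyacrylate; 19 5-(benzyloxy)-3-chloro-2-(trimethylsilyl)phenyl trifluoromethanesulfonate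
Product: 22 7-(benzyloxy)-3-[7-(benzyloxy)-5-methoxy-2,2-dimethylchroman-6-yl]-5-chloro-4H-chromen-4-one, via cesium enolate 20 (not isolated), via 5-(benzyloxy)-3-chlorobenzyne 21 (not isolated)
Conditions: CsF (5 equiv), THF, rt, 30 min; then 19 (1.5 equiv) in THF added over 6 h, 65 °C
Reagents that add atoms: none
Why: Proposed new method: CsF first turns 12 into cesium enolate 20 and then attacks silicon in 19, so that loss of triflate releases aryne 21; the enolate oxygen adds to the aryne carbon remote from chlorine (O1–C8a), and the carbanion thus placed at C4a, cis to the ester across C2=C3, adds to the ester carbonyl (C4a–C4) and expels methoxide, which takes back the proton stored as CsHF2. The closest known reaction type is the CsF-mediated annulation of arynes with salicylate esters to xanthones, where a phenoxide and its ortho ester play these two roles; new here is that the O–C=C–C(=O)OMe unit is an open-chain enolate and not part of a benzene ring. Ring C closes by a 6-exo-trig addition to the ester carbonyl followed by elimination, and no stereocentre is created. Regioselectivity at the aryne is secured by the C5 chlorine, whose inductive pull distorts the triple bond so that the nucleophile enters at the meta carbon and the negative charge builds up next to chlorine, while the 7-benzyloxy group by itself would allow both orientations. Attack through oxygen and not carbon is expected because the α-carbon of 20 carries the twisted ring B with both ortho positions occupied, so that C-arylation would have to build a quaternary centre against it. The closure further needs the U-shaped Z enolate, which THF should favour as a contact ion pair with cesium bridging both oxygens, and it must outrun protonation, which is why 12 is deprotonated completely before 19 is fed in slowly.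

**Step 13**
Reactants: 22 7-(benzyloxy)-3-[7-(benzyloxy)-5-methoxy-2,2-dimethylchroman-6-yl]-5-chloro-4H-chromen-4-one
Product: 24 glycyrrhizaisoflavone C, via dechlorinated dibenzyl ether 23 (not isolated)
Conditions: H2 (1 atm), 10% Pd/C, Et3N (1.1 equiv), EtOAc/MeOH, rt
Reagents that add atoms: none
Why: Catalytic hydrogenolysis in which amine-promoted hydrodechlorination of C5–Cl should go first and convert the amine into its hydrochloride, so that it no longer slows cleavage of the two aryl benzyl ethers, while the C2=C3 bond, a vinylogous ester shielded by the twisted ring B, should survive at 1 atm.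

**Compound list**
1 | 2,4,6-trihydroxyacetophenone | CC(=O)c1c(O)cc(O)cc1O | starting material
2 | prenyl bromide (1-bromo-3-methylbut-2-ene) | CC(C)=CCBr | starting material
3 | 2,4,6-trihydroxy-3-(3-methylbut-2-enyl)acetophenone | CC(=O)c1c(O)cc(O)c(CC=C(C)C)c1O | intermediate
4 | 2-hydroxy-4,6-bis(methoxymethoxy)-3-(3-methylbut-2-enyl)acetophenone | CC(=O)c1c(OCOC)cc(OCOC)c(CC=C(C)C)c1O | intermediate
5 | 2-methoxy-4,6-bis(methoxymethoxy)-3-(3-methylbut-2-enyl)acetophenone | CC(=O)c1c(OCOC)cc(OCOC)c(CC=C(C)C)c1OC | intermediate
6 | 4,6-dihydroxy-2-methoxy-3-(3-methylbut-2-enyl)acetophenone (prenylated diol) | CC(=O)c1c(O)cc(O)c(CC=C(C)C)c1OC | intermediate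
7 | 6-acetyl-7-hydroxy-5-methoxy-2,2-dimethylchroman | CC(=O)c1c(O)cc2c(c1OC)CCC(C)(C)O2 | intermediate
8 | 6-acetyl-7-(benzyloxy)-5-methoxy-2,2-dimethylchroman | CC(=O)c1c(OCc3ccccc3)cc2c(c1OC)CCC(C)(C)O2 | intermediate
9 | methyl 2-[7-(benzyloxy)-5-methoxy-2,2-dimethylchroman-6-yl]acetate | COC(=O)Cc1c(OCc3ccccc3)cc2c(c1OC)CCC(C)(C)O2 | intermediate
10 | methyl formate | COC=O | starting material
11 | sodium (Z)-enolate of 12 | [Na+].[O-]/C=C(/c1c(OC)c2c(cc1OCc1ccccc1)OC(C)(C)CC2)C(=O)OC | intermediate
12 | methyl (Z)-2-[7-(benzyloxy)-5-methoxy-2,2-dimethylchroman-6-yl]-3-hydroxyacrylate | O/C=C(/c1c(OC)c2c(cc1OCc1ccccc1)OC(C)(C)CC2)C(=O)OC | intermediate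
13 | 5-chlororesorcinol | Oc1cc(O)cc(Cl)c1 | starting material
14 | 4-bromo-5-chlororesorcinol | Oc1cc(O)c(Br)c(Cl)c1 | intermediate
15 | 4-bromo-5-chloro-1,3-bis(trimethylsilyloxy)benzene | C[Si](C)(C)Oc1cc(O[Si](C)(C)C)c(Br)c(Cl)c1 | intermediate
16 | lithium 3-chloro-2-(trimethylsilyl)-5-(trimethylsilyloxy)phenoxide | [Li+].[O-]c1cc(O[Si](C)(C)C)cc(Cl)c1[Si](C)(C)C | intermediate
17 | 3-chloro-2-(trimethylsilyl)-5-(trimethylsilyloxy)phenyl trifluoromethanesulfonate | C[Si](C)(C)Oc1cc(Cl)c([Si](C)(C)C)c(OS(=O)(=O)C(F)(F)F)c1 | intermediate
18 | 3-chloro-5-hydroxy-2-(trimethylsilyl)phenyl trifluoromethanesulfonate | Oc1cc(Cl)c([Si](C)(C)C)c(OS(=O)(=O)C(F)(F)F)c1 | intermediate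
19 | 5-(benzyloxy)-3-chloro-2-(trimethylsilyl)phenyl trifluoromethanesulfonate | C[Si](C)(C)c1c(Cl)cc(OCc2ccccc2)cc1OS(=O)(=O)C(F)(F)F | intermediate
20 | cesium (Z)-enolate of 12 | [Cs+].[O-]/C=C(/c1c(OC)c2c(cc1OCc1ccccc1)OC(C)(C)CC2)C(=O)OC | intermediate
21 | 5-(benzyloxy)-3-chlorobenzyne | ClC1=CC(OCc2ccccc2)=CC#C1 | intermediate
22 | 7-(benzyloxy)-3-[7-(benzyloxy)-5-methoxy-2,2-dimethylchroman-6-yl]-5-chloro-4H-chromen-4-one | COc1c2c(cc(OCc3ccccc3)c1-c1coc3cc(OCc4ccccc4)cc(Cl)c3c1=O)OC(C)(C)CC2 | intermediate
23 | 7-(benzyloxy)-3-[7-(benzyloxy)-5-methoxy-2,2-dimethylchroman-6-yl]-4H-chromen-4-one | COc1c2c(cc(OCc3ccccc3)c1-c1coc3cc(OCc4ccccc4)ccc3c1=O)OC(C)(C)CC2 | intermediate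
24 | glycyrrhizaisoflavone C | COc1c2c(cc(O)c1-c1coc3cc(O)ccc3c1=O)OC(C)(C)CC2 | target

**Total step count:** 13. **Longest linear sequence:** 9 steps (steps 1 to 7, 12, 13). Steps 8 to 11 form the second branch.

**Steps most likely to fail**

1. **Step 12.** Four processes could divert the annulation:
   - arylation of the enolate at carbon followed by acyl transfer;
   - O-arylation out of the extended E enolate, after which the C4a carbanion cannot reach the ester;
   - proton capture by that carbanion;
   - loss of chloride from it.

2. **Step 6.** Attack of the oxidant on the very electron-rich ring at C8–H, or slow enol ether formation at the doubly ortho-flanked ketone, could outweigh the aryl shift. The fallback sets out from 8 and moves the oxidation state along the chain with sulfur instead of a metal oxidant.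
   - Willgerodt–Kindler reaction (S8, morpholine, 130 °C) should give 2-[7-(benzyloxy)-5-methoxy-2,2-dimethylchroman-6-yl]-1-(morpholin-4-yl)ethanethione F1.
   - Hydrolysis (NaOH, EtOH/H2O, reflux, then acid) should give 2-[7-(benzyloxy)-5-methoxy-2,2-dimethylchroman-6-yl]acetic acid F2.
   - Esterification with MeI and K2CO3 in DMF comes back to the route at 9.

3. **Step 2.** Poor site selectivity between the two hydroxyls ortho to the acetyl group would put the methyl ether of step 3 on the wrong oxygen. The fallback sets out from 1 and closes ring D first, on a symmetric intermediate.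
   - Selective alkylation of the unchelated 4-OH with 3-chloro-3-methylbut-1-yne (K2CO3, KI, CuI cat., acetone) should give 2,6-dihydroxy-4-(2-methylbut-3-yn-2-yloxy)acetophenone F3.
   - Thermal aryl propargyl ether Claisen rearrangement and electrocyclisation (xylene, 140 °C) should give 6-acetyl-5,7-dihydroxy-2,2-dimethyl-2H-chromene F4 as the only possible isomer.
   - Hydrogenation (H2, 10% Pd/C, EtOAc) should give 6-acetyl-5,7-dihydroxy-2,2-dimethylchroman F5.
   - A single benzylation (BnBr 1.0 equiv, K2CO3, acetone) should take the 7-OH, whose only ring neighbour is C8–H, to give 6-acetyl-7-(benzyloxy)-5-hydroxy-2,2-dimethylchroman F6.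
   - Methylation of the remaining chelated 5-OH (MeI, K2CO3, DMF) comes back to the route at 8.

**Further compounds**
F1 | step 6 | 2-[7-(benzyloxy)-5-methoxy-2,2-dimethylchroman-6-yl]-1-(morpholin-4-yl)ethanethione | S=C(Cc1c(OCc3ccccc3)cc2c(c1OC)CCC(C)(C)O2)N1CCOCC1
F2 | step 6 | 2-[7-(benzyloxy)-5-methoxy-2,2-dimethylchroman-6-yl]acetic acid | OC(=O)Cc1c(OCc3ccccc3)cc2c(c1OC)CCC(C)(C)O2
F3 | step 2 | 2,6-dihydroxy-4-(2-methylbut-3-yn-2-yloxy)acetophenone | CC(=O)c1c(O)cc(OC(C)(C)C#C)cc1O
F4 | step 2 | 6-acetyl-5,7-dihydroxy-2,2-dimethyl-2H-chromene | CC(=O)c1c(O)cc2c(c1O)C=CC(C)(C)O2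
F5 | step 2 | 6-acetyl-5,7-dihydroxy-2,2-dimethylchroman | CC(=O)c1c(O)cc2c(c1O)CCC(C)(C)O2
F6 | step 2 | 6-acetyl-7-(benzyloxy)-5-hydroxy-2,2-dimethylchroman | CC(=O)c1c(OCc3ccccc3)cc2c(c1O)CCC(C)(C)O2
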